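**Strategy.** Everything rests on closing the tetrahydrofuran ring (O–C9–C11–C12–C13, labdane numbering) at C12–C13 by intramolecular alkylation of a lactone enolate. The spiro carbon C13 is at once the ether carbon of this ring and a ring carbon of the butyrolactone; with C16 held temporarily at the carboxyl level, C13 is an enolate carbon. In the precursor the hindered C9 oxygen carries a lactone made from purchased (R)-5-(hydroxymethyl)butyrolactone and C12 bears iodide. One operation forms the spirocycle and sets C13 anti to the lactone stereocentre, whose trityloxymethyl arm is later excised as formaldehyde while the stereocentre itself becomes the C15 carbonyl. The decalin comes from sclareolide.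

Key step: step 14

Assumption: labdane numbering is used throughout (ring A C1–C5/C10, ring B C5–C10, side chain C11–C16); (+)-sclareolide and (R)-5-(hydroxymethyl)dihydrofuran-2(3H)-one are taken as purchasable.

**Step 1**
Reactants: 1 (+)-sclareolide
Product: 2 methyl 13,14,15,16-tetranorlabd-8-en-12-oate
Conditions: conc. H2SO4, MeOH, reflux
Reagents that add atoms: methanol, CO
Why: Acid-catalysed lactone methanolysis followed by E1 dehydration and double-bond equilibration should deliver mainly the tetrasubstituted C8=C9 alkene (minor alkene isomers are removed by chromatography), leaving C5 and C10 untouched.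

**Step 2**
Reactants: 2 methyl 13,14,15,16-tetranorlabd-8-en-12-oate
Product: 3 13,14,15,16-tetranorlabd-8-en-12-ol
Conditions: LiAlH4, THF, 0 °C
Reagents that add atoms: none
Why: LiAlH4 ester reduction gives the primary C12 alcohol without touching the tetrasubstituted alkene.

**Step 3**
Reactants: 3 13,14,15,16-tetranorlabd-8-en-12-ol
Product: 4 12-chloro-13,14,15,16-tetranorlabd-8-ene
Conditions: PPh3, CCl4, CH2Cl2, 40 °C
Reagents that add atoms: tetrachloromethane, ClC(Cl)(Cl)Cl
Why: Appel chlorination (SN2 at C12) installs a chloride that is inert to the ring B chemistry that follows and is the latent electrophile for the ring closure.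

**Step 4**
Reactants: 4 12-chloro-13,14,15,16-tetranorlabd-8-ene
Product: 5 12-chloro-13,14,15,16-tetranorlabd-8-en-7-one
Conditions: CrO3, 3,5-dimethylpyrazole, CH2Cl2, −20 °C
Reagents that add atoms: chromium trioxide, O=[Cr](=O)=O
Why: Allylic C–H oxidation with the CrO3–3,5-dimethylpyrazole complex should take place at the ring methylene C7, whose axial C–H bond overlaps the alkene, in preference to the crowded C11 and the primary C17 positions.

**Step 5**
Reactants: 5 12-chloro-13,14,15,16-tetranorlabd-8-en-7-one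
Product: 6 12-chloro-8α,9α-epoxy-13,14,15,16-tetranorlabdan-7-one
Conditions: 30% H2O2, NaOH, MeOH, 0 → 23 °C
Reagents that add atoms: hydrogen peroxide, OO
Why: Weitz–Scheffer nucleophilic epoxidation, in which hydroperoxide adds to C9 from the α face opposite the axial C10 methyl group, sets the 9α-oxygen (and transiently C8).

**Step 6**
Reactants: 6 12-chloro-8α,9α-epoxy-13,14,15,16-tetranorlabdan-7-one
Product: 7 12-chloro-9α-hydroxy-13,14,15,16-tetranorlabdan-7-one (8α-methyl)
Conditions: SmI2, THF–MeOH, −78 °C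
Reagents that add atoms: none
Why: Single-electron reductive opening of the α,β-epoxy ketone cleaves the C8–O bond next to the carbonyl and keeps the C9–O bond, and axial (β-face) protonation of the trivalent samarium enolate sets 8β-H, which is also the more stable equatorial 8α-methyl arrangement.

**Step 7**
Reactants: 7 12-chloro-9α-hydroxy-13,14,15,16-tetranorlabdan-7-one (8α-methyl)
Product: 9 7-(tert-butyldimethylsilyloxy)-12-chloro-13,14,15,16-tetranorlabd-6-en-9α-ol, via dilithium alkoxide-enolate 8 (not isolated)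
Conditions: LiN(iPr)2 (2.5 equiv), THF, −78 °C; TBSCl, DMPU, −78 → −40 °C
Reagents that add atoms: tert-butyldimethylsilyl chloride, CC(C)(C)[Si](C)(C)Cl
Why: Kinetic enolisation and O-silylation: once the 9-hydroxyl is deprotonated, the second equivalent of amide removes a C6 proton (C8 is tertiary and next to the alkoxide), and only the enolate oxygen is silylated because the tertiary alkoxide is too hindered; no stereocentre changes.

**Step 8**
Reactants: 9 7-(tert-butyldimethylsilyloxy)-12-chloro-13,14,15,16-tetranorlabd-6-en-9α-ol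
Product: 11 7β-(tert-butyldimethylsilyloxy)-12-chloro-13,14,15,16-tetranorlabdane-6α,9α-diol, via C6 alkylborane 10 (not isolated)
Conditions: BH3·THF, THF, 0 → 23 °C; then 30% H2O2, aq NaHCO3, 0 °C
Reagents that add atoms: hydrogen peroxide, OO
Why: Hydroboration–oxidation of the silyl enol ether places boron on C6 (β to oxygen) and hydrogen on C7 from the α face, because the β face is blocked by the axial methyl groups on C4 and C10, so oxidation with retention gives the 6α-hydroxyl and the 7β-silyloxy group (trans, both equatorial).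

**Step 9**
Reactants: 11 7β-(tert-butyldimethylsilyloxy)-12-chloro-13,14,15,16-tetranorlabdane-6α,9α-diol
Product: 12 6α-benzyloxy-7β-(tert-butyldimethylsilyloxy)-12-chloro-13,14,15,16-tetranorlabdan-9α-ol
Conditions: 2-benzyloxy-1-methylpyridinium triflate, MgO, PhCF3, 85 °C
Reagents that add atoms: 2-benzyloxy-1-methylpyridinium triflate, C[n+]1ccccc1OCc1ccccc1.[O-]S(=O)(=O)C(F)(F)F
Why: Neutral benzyl transfer from the 2-benzyloxypyridinium salt etherifies the secondary 6α-hydroxyl in preference to the far more hindered tertiary 9α-hydroxyl and, being base-free, avoids silyl migration from O7 to O6.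

**Step 10**
Reactants: 13 (R)-5-(hydroxymethyl)dihydrofuran-2(3H)-one
Product: 14 (R)-5-[(trityloxy)methyl]dihydrofuran-2(3H)-one
Conditions: TrCl, pyridine, DMAP (cat.), 23 °C
Reagents that add atoms: trityl chloride, ClC(c1ccccc1)(c1ccccc1)c1ccccc1
Why: Tritylation of the primary alcohol (SN1-type ether formation) installs the bulky group that later shields one face of the lactone, and the lactone stereocentre is untouched.

**Step 11**
Reactants: 14 (R)-5-[(trityloxy)methyl]dihydrofuran-2(3H)-one
Product: 16 (R)-3-diazo-5-[(trityloxy)methyl]dihydrofuran-2(3H)-one, via trifluoroacetyl lactone 15 (not isolated)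
Conditions: LiN(SiMe3)2, THF, −78 °C; CF3CO2CH2CF3; then MsN3, Et3N, H2O, MeCN, 23 °C
Reagents that add atoms: methanesulfonyl azide, CS(=O)(=O)N=[N+]=[N-]
Why: Detrifluoroacetylative diazo transfer: Claisen-type trifluoroacetylation of the lactone enolate activates C3 for diazo transfer from the sulfonyl azide with loss of the trifluoroacetyl group, without affecting C5.

**Step 12**
Reactants: 12 6α-benzyloxy-7β-(tert-butyldimethylsilyloxy)-12-chloro-13,14,15,16-tetranorlabdan-9α-ol; 16 (R)-3-diazo-5-[(trityloxy)methyl]dihydrofuran-2(3H)-one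
Product: 17 9α-O-{(5R)-2-oxo-5-[(trityloxy)methyl]tetrahydrofuran-3-yl} ether of 12 (both epimers at the lactone α-carbon C13)
Conditions: Rh2(OAc)4 (2 mol %), CH2Cl2, 23 °C, 16 (3 equiv) added slowly
Reagents that add atoms: none
Why: Dirhodium-carbenoid O–H insertion (oxonium ylide formation, then proton transfer) is one of the few ether syntheses that tolerate a hindered tertiary alcohol; the configuration created at C13 is irrelevant because it is erased in step 14, and C15 is untouched.

**Step 13**
Reactants: 17 9α-O-{(5R)-2-oxo-5-[(trityloxy)methyl]tetrahydrofuran-3-yl} ether of 12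
Product: 18 the 12-iodide corresponding to 17
Conditions: NaI, 2-butanone, 80 °C
Reagents that add atoms: sodium iodide, [Na+].[I-]
Why: Finkelstein halide exchange (SN2) converts the unreactive primary chloride into the iodide needed for ring closure at low temperature.

**Step 14**
Reactants: 18 the 12-iodide corresponding to 17
Product: 20 (13R,15R)-6α-benzyloxy-7β-(tert-butyldimethylsilyloxy)-9α,13-epoxy-15-[(trityloxy)methyl]labdan-16,15-olide (spiro compound with the reversed lactone C16(=O)–O–C15), via potassium lactone enolate 19 (not isolated)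
Conditions: KN(SiMe3)2, THF, −78 → −20 °C
Reagents that add atoms: none
Why: KN(SiMe3)2 removes the C13 proton (α to the lactone carbonyl C16 and to the ether oxygen) to give a planar potassium enolate, which erases the C13 epimer mixture, and the enolate carbon then displaces the primary iodide at C12 in an intramolecular SN2 reaction. The closest known reaction type is the α-alkylation of γ-substituted γ-butyrolactone enolates, used here as a spiro-annulating intramolecular enolate alkylation. The tetrahydrofuran ring O–C9–C11–C12–C13 closes in the 5-exo-tet mode, with the enolate double bond C13=C16 exocyclic to the new ring. The new stereocentre C13 is controlled by the lactone stereocentre C15: C12 should enter on the enolate face anti to the trityloxymethyl group (1,3-induction), which corresponds to 13R. The step needs face selectivity and C- over O-alkylation; these are secured by the bulky trityl group on one face, by the nearly symmetric flanking of the ether oxygen by C8 and C10 (so the decalin exerts no opposing bias), and by the preference for a five- over a seven-membered ring. E2 loss of HI should be outrun by the ring closure because the nucleophile is held five atoms from C12.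

**Step 15**
Reactants: 20 (13R,15R)-spiro lactone
Product: 21 (13R,15R)-6α-benzyloxy-7β-(tert-butyldimethylsilyloxy)-9α,13-epoxy-15-[(trityloxy)methyl]labdane-15,16-diol
Conditions: LiAlH4, THF, 0 → 23 °C
Reagents that add atoms: none
Why: LiAlH4 reduction of the lactone to the 1,4-diol turns the C16 carbonyl into the CH2OH of the target lactone and leaves the ring oxygen on C15 as a secondary alcohol; no stereocentre is affected.

**Step 16**
Reactants: 21 (13R,15R)-15,16-diol
Product: 22 (13R,15R)-7β-(tert-butyldimethylsilyloxy)-9α,13-epoxy-15-(hydroxymethyl)labdane-6α,15,16-triol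
Conditions: H2 (1 atm), Pd(OH)2/C, EtOAc–EtOH, 23 °C
Reagents that add atoms: none
Why: Hydrogenolysis over Pd(OH)2/C cleaves the benzyl and trityl ethers in one operation while the silyl ether on O7 stays in place.

**Step 17**
Reactants: 22 (13R,15R)-tetraol
Product: 24 (13R)-7β-(tert-butyldimethylsilyloxy)-9α,13-epoxy-6α-hydroxylabdane 15,16-lactol (both anomers), via hydroxy aldehyde 23 (not isolated)
Conditions: NaIO4, THF–H2O (pH 7 buffer), 0 → 23 °C
Reagents that add atoms: none
Why: Periodate (Malaprade) cleavage of the only free 1,2-diol removes the former trityloxymethyl carbon as formaldehyde, and the C15 aldehyde is trapped by the C16 hydroxyl as the five-membered lactol; O7 is silylated, so ring B is not cleaved.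

**Step 18**
Reactants: 24 (13R)-lactol
Product: 25 (13R)-7β-(tert-butyldimethylsilyloxy)-9α,13-epoxy-6-oxolabdan-15,16-olide
Conditions: Pr4N[RuO4] (5 mol %), N-methylmorpholine N-oxide, 4 Å sieves, CH2Cl2, 23 °C
Reagents that add atoms: none
Why: Ley–Griffith oxidation converts the lactol into the lactone (C15 carbonyl) and the 6α-alcohol into the C6 ketone at once; C5 keeps the more stable trans ring fusion and the silyl group on O7 prevents ketol isomerisation.

**Step 19**
Reactants: 25 (13R)-7β-silyloxy keto lactone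
Product: 26 (13R)-9α,13-epoxy-7β-hydroxy-6-oxolabdan-15,16-olide (target)
Conditions: HF·pyridine, THF, 0 → 23 °C
Reagents that add atoms: none
Why: Acidic fluoride-mediated desilylation frees the 7β-hydroxyl without base, which avoids retro-oxa-Michael opening at C13 and α-ketol isomerisation, and gives the target.

**Compound list**

1 | (+)-sclareolide | C[C@@]12CC[C@H]3C(C)(C)CCC[C@]3(C)[C@H]1CC(=O)O2 | starting material
2 | methyl 13,14,15,16-tetranorlabd-8-en-12-oate | CC1=C(CC(=O)OC)[C@@]2(C)CCCC(C)(C)[C@@H]2CC1 | intermediate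
3 | 13,14,15,16-tetranorlabd-8-en-12-ol | CC1=C(CCO)[C@@]2(C)CCCC(C)(C)[C@@H]2CC1 | intermediate
4 | 12-chloro-13,14,15,16-tetranorlabd-8-ene | CC1=C(CCCl)[C@@]2(C)CCCC(C)(C)[C@@H]2CC1 | intermediate
5 | 12-chloro-13,14,15,16-tetranorlabd-8-en-7-one | CC1=C(CCCl)[C@@]2(C)CCCC(C)(C)[C@@H]2CC1=O | intermediate
6 | 12-chloro-8α,9α-epoxy-13,14,15,16-tetranorlabdan-7-one | C[C@]12O[C@@]1(CCCl)[C@@]3(C)CCCC(C)(C)[C@@H]3CC2=O | intermediate
7 | 12-chloro-9α-hydroxy-13,14,15,16-tetranorlabdan-7-one (8α-methyl) | C[C@@H]1C(=O)C[C@H]2C(C)(C)CCC[C@]2(C)[C@@]1(O)CCCl | intermediate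
8 | dilithium 9-alkoxide C6=C7 enolate of 7 (not isolated) | C[C@@H]1C([O-])=C[C@H]2C(C)(C)CCC[C@]2(C)[C@@]1([O-])CCCl.[Li+].[Li+] | intermediate
9 | 7-(tert-butyldimethylsilyloxy)-12-chloro-13,14,15,16-tetranorlabd-6-en-9α-ol | C[C@@H]1C(O[Si](C)(C)C(C)(C)C)=C[C@H]2C(C)(C)CCC[C@]2(C)[C@@]1(O)CCCl | intermediate
10 | 6α-boryl-7β-(tert-butyldimethylsilyloxy)-12-chloro-13,14,15,16-tetranorlabdan-9α-ol (alkylborane drawn as RBH2, not isolated) | C[C@@H]1[C@@H](O[Si](C)(C)C(C)(C)C)[C@H](B)[C@H]2C(C)(C)CCC[C@]2(C)[C@@]1(O)CCCl | intermediate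
11 | 7β-(tert-butyldimethylsilyloxy)-12-chloro-13,14,15,16-tetranorlabdane-6α,9α-diol | C[C@@H]1[C@@H](O[Si](C)(C)C(C)(C)C)[C@H](O)[C@H]2C(C)(C)CCC[C@]2(C)[C@@]1(O)CCCl | intermediate
12 | 6α-benzyloxy-7β-(tert-butyldimethylsilyloxy)-12-chloro-13,14,15,16-tetranorlabdan-9α-ol | C[C@@H]1[C@@H](O[Si](C)(C)C(C)(C)C)[C@H](OCc3ccccc3)[C@H]2C(C)(C)CCC[C@]2(C)[C@@]1(O)CCCl | intermediate
13 | (R)-5-(hydroxymethyl)dihydrofuran-2(3H)-one | O=C1CC[C@H](CO)O1 | starting material
14 | (R)-5-[(trityloxy)methyl]dihydrofuran-2(3H)-one | O=C1CC[C@H](COC(c2ccccc2)(c2ccccc2)c2ccccc2)O1 | intermediate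
15 | (5R)-3-(trifluoroacetyl)-5-[(trityloxy)methyl]dihydrofuran-2(3H)-one (not isolated) | O=C1C(C(=O)C(F)(F)F)C[C@H](COC(c2ccccc2)(c2ccccc2)c2ccccc2)O1 | intermediate
16 | (R)-3-diazo-5-[(trityloxy)methyl]dihydrofuran-2(3H)-one | O=C1C(=[N+]=[N-])C[C@H](COC(c2ccccc2)(c2ccccc2)c2ccccc2)O1 | intermediate
17 | 9α-O-{(5R)-2-oxo-5-[(trityloxy)methyl]tetrahydrofuran-3-yl} ether of 12 (both C13 epimers) | C[C@@H]1[C@@H](O[Si](C)(C)C(C)(C)C)[C@H](OCc3ccccc3)[C@H]2C(C)(C)CCC[C@]2(C)[C@@]1(OC3C[C@H](COC(c4ccccc4)(c4ccccc4)c4ccccc4)OC3=O)CCCl | intermediate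
18 | 12-iodide corresponding to 17 | C[C@@H]1[C@@H](O[Si](C)(C)C(C)(C)C)[C@H](OCc3ccccc3)[C@H]2C(C)(C)CCC[C@]2(C)[C@@]1(OC3C[C@H](COC(c4ccccc4)(c4ccccc4)c4ccccc4)OC3=O)CCI | intermediate
19 | potassium lactone enolate of 18 (C13=C16, not isolated) | C[C@@H]1[C@@H](O[Si](C)(C)C(C)(C)C)[C@H](OCc3ccccc3)[C@H]2C(C)(C)CCC[C@]2(C)[C@@]1(OC3=C([O-])O[C@@H](COC(c4ccccc4)(c4ccccc4)c4ccccc4)C3)CCI.[K+] | intermediate
20 | (13R,15R)-6α-benzyloxy-7β-(tert-butyldimethylsilyloxy)-9α,13-epoxy-15-[(trityloxy)methyl]labdan-16,15-olide | C[C@@H]1[C@@H](O[Si](C)(C)C(C)(C)C)[C@H](OCc3ccccc3)[C@H]2C(C)(C)CCC[C@]2(C)[C@@]12CC[C@@]1(C(=O)O[C@@H](COC(c3ccccc3)(c3ccccc3)c3ccccc3)C1)O2 | intermediate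
21 | (13R,15R)-6α-benzyloxy-7β-(tert-butyldimethylsilyloxy)-9α,13-epoxy-15-[(trityloxy)methyl]labdane-15,16-diol | C[C@@H]1[C@@H](O[Si](C)(C)C(C)(C)C)[C@H](OCc3ccccc3)[C@H]2C(C)(C)CCC[C@]2(C)[C@@]12CC[C@](CO)(C[C@@H](O)COC(c3ccccc3)(c3ccccc3)c3ccccc3)O2 | intermediate
22 | (13R,15R)-7β-(tert-butyldimethylsilyloxy)-9α,13-epoxy-15-(hydroxymethyl)labdane-6α,15,16-triol | C[C@@H]1[C@@H](O[Si](C)(C)C(C)(C)C)[C@H](O)[C@H]2C(C)(C)CCC[C@]2(C)[C@@]12CC[C@](CO)(C[C@@H](O)CO)O2 | intermediate
23 | (13R)-7β-(tert-butyldimethylsilyloxy)-9α,13-epoxy-6α,16-dihydroxylabdan-15-al (not isolated) | C[C@@H]1[C@@H](O[Si](C)(C)C(C)(C)C)[C@H](O)[C@H]2C(C)(C)CCC[C@]2(C)[C@@]12CC[C@](CO)(CC=O)O2 | intermediate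
24 | (13R)-7β-(tert-butyldimethylsilyloxy)-9α,13-epoxy-6α-hydroxylabdane 15,16-lactol (anomers) | C[C@@H]1[C@@H](O[Si](C)(C)C(C)(C)C)[C@H](O)[C@H]2C(C)(C)CCC[C@]2(C)[C@@]12CC[C@@]1(COC(O)C1)O2 | intermediate
25 | (13R)-7β-(tert-butyldimethylsilyloxy)-9α,13-epoxy-6-oxolabdan-15,16-olide | C[C@@H]1[C@@H](O[Si](C)(C)C(C)(C)C)C(=O)[C@H]2C(C)(C)CCC[C@]2(C)[C@@]12CC[C@@]1(COC(=O)C1)O2 | intermediate
26 | (13R)-9α,13-epoxy-7β-hydroxy-6-oxolabdan-15,16-olide | C[C@@H]1[C@@H](O)C(=O)[C@H]2C(C)(C)CCC[C@]2(C)[C@@]12CC[C@@]1(COC(=O)C1)O2 | target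

**Step count.** Total: 19 steps. Longest linear sequence: 17 steps (steps 1–9 and 12–19, from sclareolide); steps 10–11 prepare the diazo lactone.

**Steps most likely to fail**

Step 12. The rhodium carbenoid from 16 may undergo 1,2-hydride shift to the butenolide, or dimerise, faster than it is intercepted by the very hindered axial 9α-hydroxyl. The fallback sets out from 12 and comes back at 17; it alkylates the oxygen with the smallest, shift-free carbenoid and builds the lactone afterwards. Alcohol 12 is treated with ethyl diazoacetate and Rh2(OAc)4 to give ethyl {[6α-benzyloxy-7β-(tert-butyldimethylsilyloxy)-12-chloro-13,14,15,16-tetranorlabdan-9α-yl]oxy}acetate F1. Its aluminium enolate (LiN(iPr)2, then Et2AlCl, THF, −78 °C, where the primary chloride is still inert) opens (R)-trityl glycidyl ether at the terminal carbon to give the (4R)-4-hydroxy-5-(trityloxy)pentanoate F2. F2 lactonises with pyridinium p-toluenesulfonate to 17.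

Step 14. Facial discrimination at the fully substituted enolate carbon may be poor, or E2 loss of HI may compete with ring closure. The fallback sets out from 12 and comes back at 20; it reverses the order of the two bond formations at C13 and gives up the stereocontrol. Methyl diazoacetate and Rh2(OAc)4 convert 12 into the methyl alkoxyacetate F3. KN(SiMe3)2 in THF–DMPU then closes the tetrahydrofuran through the same C12–C13 bond from this unhindered glycolate enolate, giving methyl 6α-benzyloxy-7β-(tert-butyldimethylsilyloxy)-9α,13-epoxy-14,15-dinorlabdan-16-oate F4. The enolate of F4 (LiN(iPr)2, Et2AlCl) opens (R)-trityl glycidyl ether and the resulting alkoxide lactonises to 20 together with its C13 epimer. The two are diastereomers because C15 is fixed, and the epimer is removed by chromatography.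

Step 4. Oxidation may occur at the wrong allylic position (C11 or C17), or over-oxidation may take place. The fallback sets out from 4 and comes back at 5; it brings the oxygen in through the alkene instead of a C–H bond. Epoxidation of 4 with mCPBA/NaHCO3 from the α face gives 12-chloro-8α,9α-epoxy-13,14,15,16-tetranorlabdane F5. Al(OiPr)3 in refluxing toluene isomerises F5 to the tertiary allylic alcohol 12-chloro-13,14,15,16-tetranorlabd-7-en-9α-ol F6. [C5H5NH][CrO3Cl] (pyridinium chlorochromate) in CH2Cl2 then effects the Dauben oxidative 1,3-transposition of F6 to enone 5.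

Further compounds
F1 | step 12 | ethyl {[6α-benzyloxy-7β-(tert-butyldimethylsilyloxy)-12-chloro-13,14,15,16-tetranorlabdan-9α-yl]oxy}acetate | C[C@@H]1[C@@H](O[Si](C)(C)C(C)(C)C)[C@H](OCc3ccccc3)[C@H]2C(C)(C)CCC[C@]2(C)[C@@]1(OCC(=O)OCC)CCCl
F2 | step 12 | ethyl (4R)-2-{[6α-benzyloxy-7β-(tert-butyldimethylsilyloxy)-12-chloro-13,14,15,16-tetranorlabdan-9α-yl]oxy}-4-hydroxy-5-(trityloxy)pentanoate (both C2 epimers) | C[C@@H]1[C@@H](O[Si](C)(C)C(C)(C)C)[C@H](OCc3ccccc3)[C@H]2C(C)(C)CCC[C@]2(C)[C@@]1(OC(C[C@@H](O)COC(c3ccccc3)(c3ccccc3)c3ccccc3)C(=O)OCC)CCCl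
F3 | step 14 | methyl {[6α-benzyloxy-7β-(tert-butyldimethylsilyloxy)-12-chloro-13,14,15,16-tetranorlabdan-9α-yl]oxy}acetate | C[C@@H]1[C@@H](O[Si](C)(C)C(C)(C)C)[C@H](OCc3ccccc3)[C@H]2C(C)(C)CCC[C@]2(C)[C@@]1(OCC(=O)OC)CCCl
F4 | step 14 | methyl 6α-benzyloxy-7β-(tert-butyldimethylsilyloxy)-9α,13-epoxy-14,15-dinorlabdan-16-oate (both C13 epimers) | C[C@@H]1[C@@H](O[Si](C)(C)C(C)(C)C)[C@H](OCc3ccccc3)[C@H]2C(C)(C)CCC[C@]2(C)[C@@]12CCC(C(=O)OC)O2
F5 | step 4 | 12-chloro-8α,9α-epoxy-13,14,15,16-tetranorlabdane | C[C@]12O[C@@]1(CCCl)[C@@]3(C)CCCC(C)(C)[C@@H]3CC2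
F6 | step 4 | 12-chloro-13,14,15,16-tetranorlabd-7-en-9α-ol | CC1=CC[C@H]2C(C)(C)CCC[C@]2(C)[C@@]1(O)CCCl
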